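## The problem

Magnolignan H (23) is a 2,3-dihydrobenzofuran whose benzene ring (C3a to C7a) is substituted at every position but C5: an allyl group at C4, a 4-allylphenoxy group at C6 and a free hydroxyl at C7, next to the ring oxygen O1 on C7a. C2 carries CH2OH and C3 carries a 4-hydroxy-3-(5-allyl-2-hydroxyphenyl)phenyl group; the two are cis, (2R,3S), which is the less stable arrangement. These are the only stereocentres and they are neighbours, so nothing remote can relay to them, and a route that sets one after the other works against the trans preference. The safer course is to create both in one suprafacial event, so that cis follows from mechanism and a chiral catalyst has only to choose the face. Once set, C2 must not sit next to a carbonyl group in the presence of base, and the doubly benzylic C3–H must not meet strong base or oxidants. Three terminal allyl groups, which move into conjugation under metal hydrides, strong base or hot acid, and three phenols on electron-rich rings limit what can be done late. The three contiguous aryl–oxygen bonds at C6, C7 and C7a point to a 3,4,5-trioxygenated benzaldehyde, whose formyl carbon sits where C4 needs a carbon substituent. That is the enabling feature: C3a–H lies between C4, which can hold the formyl group as an imine that steers a metal into C3a–H, and C7a–O1, which can hold C2 and C3 as an enol ether with an ester as the future CH2OH.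

## Retrosynthesis

From 23 back to 21. The last bonds made are the three phenolic O–H bonds (from the MOM ethers of 22) and the two aryl–allyl bonds on the phenoxy ring and on the outer ring of the biaryl (from the aryl chlorides of 21). Installing these allyl groups last is forced by the key step, whose rhodium hydride would move terminal double bonds into conjugation. A chloride para to oxygen is the smallest placeholder that survives copper, rhodium, hydride and triphenylphosphine–palladium chemistry and can still be coupled. The forward steps must transfer allyl from tin to two electron-rich aryl chlorides without double-bond migration, and cleave three acetals with acid in the presence of three allyl groups, none of which is ortho to a phenol.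

From 21 back to 17. The C4 allyl group is cut between its benzylic carbon and the vinyl group, leading through benzylic bromide 19 and alcohol 18 to aldehyde 17; the C2 hydroxymethyl group is traced to the methyl ester (20 to 21). A two-carbon Wittig homologation would pass through a labile arylacetaldehyde and cost more steps, and vinyl addition followed by deoxygenation would favour the conjugated propenyl isomer. Coupling a benzylic bromide with a vinylstannane gives the allylarene directly under neutral conditions. The ester is kept until that coupling is done, so that the benzylic alcohol is the only hydroxyl at the bromination stage, and it is reduced before the fluoride-promoted coupling, after which C2 can no longer epimerise. The forward steps must reduce a formyl group beside an activated ester and handle the cis ester without base.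

From 17 back to 15. Hydrolysis relates 17 to imine 16, and the strategic cut is made in 16: the C3–C3a bond and the C2–H bond are removed together. This opens the dihydrofuran ring, erases both stereocentres and leaves the flat, achiral Z enol ether 15. A cut at O1–C2 (phenoxide displacement) would need both centres built separately in an open chain and an inversion next to a carbonyl group; cuts at C2–C3 are examined under the alternatives. The forward reaction must let rhodium, guided by the imine nitrogen, enter C3a–H, add C3a and H to the same face of the alkene (cis from Z), let the chiral ligand pick that face, and leave the alkene geometry and the aryl chlorides alone.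

From 15 back to 8 and 12. Imine 15 comes from aldehyde 14, and the C2=C3 double bond is cut by a Horner–Wadsworth–Emmons disconnection into aryloxy phosphonoacetate 8 and biaryl aldehyde 12. This divides the molecule into halves of similar size and places the alkene geometry under thermodynamic control (ester trans to aryl, which is Z). One correction to the simplest form of this cut is needed: a phosphonate anion on a ring that also bears a free formyl group would olefinate its own kind. The formyl group is therefore carried as a dimethyl acetal through the olefination (13) and released afterwards (14).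

From 8 back to 1. The O1–C2 bond is cut as a rhodium carbenoid O–H insertion of diazophosphonoacetate 7 (one step from 6) into phenol 5, which avoids the halophilic side reactions of alpha-halo phosphonoacetates; 5 is the acetal of aldehyde 4. The diaryl ether bond of 4 is cut to boronic acid 3 and diol 2 (Chan–Lam coupling), and 2 comes from 3,4,5-trihydroxybenzaldehyde 1 by etherification of its most acidic hydroxyl. The price is one statistical step, since 2 is symmetric; it is accepted because the sequence is short and unused diol is recovered.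

From 12 back to 9 and 10. The biaryl bond is cut to 4-hydroxy-3-iodobenzaldehyde 9 and boronic acid 10 (Suzuki–Miyaura coupling), the iodide reacting in preference to the chloride; biphenol 11 is then capped as the bis-MOM ether 12.

## Roads not taken

Alternative 1: The cut is at C2–C3 together with C3–C3a: C2 and C3 are joined first in a four-membered lactone and the arene is attached to C3 afterwards. Forward, acid chloride A1 would give an aryloxyketene-derived ammonium enolate with a silylated cinchona alkaloid, LiClO4 and iPr2NEt, which adds to aldehyde A2 and lactonises to the cis-beta-lactone A3. A Lewis acid would then make C3a attack C3 with inversion, opening the lactone to the cis-2-carboxy dihydrobenzofuran.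
- Merits: metal-free asymmetric catalysis with a predictable sense of induction, full convergence, and all three allyl groups carried from the start. On paper this road is clearly shorter than the chosen one.
- Weak points: the cyclocondensation is at its best with reactive aliphatic aldehydes, whereas A2 is a hindered aryl aldehyde. A3, a 4-aryl-beta-lactone with a para oxygen on the aryl group, is prone to ionise and lose CO2. The closure needs a clean backside attack by an arene tethered through a single oxygen to the neighbouring carbon of a four-membered ring; ionisation to the benzylic cation is the easier path and would lead to the trans product.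
- Comparison: the chosen plan is longer, but its cis relation rests on syn addition to an alkene of known geometry, not on an inversion at an ionisable benzylic carbon.

Alternative 2: The cut is again C2–C3, made as a [4+2] cycloaddition with O1 bonded for the time being to the wrong carbon. Forward, a bulky chiral BINOL-derived phosphoric acid dehydrates benzhydrol A4 to an ortho-quinone methide, which adds dioxole A5 in an endo sense to give the all-cis chromane acetonide A6, with C3 as in the target.
- Merits: A4 is one aryl-metal addition away from simple halves. The catalyst class has a strong record of enantiocontrol in ortho-quinone methide cycloadditions, probably stronger than that of the chosen key step. No metal hydride is involved, so the remote allyl groups can be present.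
- Weak points: A6 is a chromane, not a dihydrobenzofuran. The acetonide must be opened, the acetal carbon reduced to the future CH2OH, the primary hydroxyl protected and O1 re-attached to C2 with inversion. Only then can the C4 allyl group be delivered by a thermal para-Claisen shift from the C7 allyl ether, at around 200 °C on a molecule holding a cis stereo-pair and three other allyl groups. A5 is volatile, not routinely available and a less tested partner than enamides or styrenes.
- Comparison: the chosen plan is no shorter overall, but its key step delivers the final ring, both centres and the C4 carbon at once.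

Alternative 3: The cut is C2–C3, made by carbene C–H insertion. Forward, hydrazone A7 is oxidised with MnO2 to diazoalkane A8, which loses N2 on a chiral dirhodium tetracarboxylate, Rh2(PTAD)4 (divalent rhodium; the enantiomer that gives the drawn configuration of A9). The donor/donor carbene inserts into the OCH2 C–H bond five atoms away to give the cis-dihydrobenzofuran A9.
- Merits: this reaction class is known to give 2,3-cis-dihydrobenzofurans with high enantioselectivity. C2 arrives at the alcohol oxidation level with no epimerisable ester, and little more than deprotection and one allyl transfer remain. In stereochemical precedent and in the number of steps after ring closure this is the strongest rival and better than the chosen plan.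
- Weak points: A8 carries four alkenes (three allyl groups and one allyl ether) and several activated C–H bonds (the OCH2O groups of the MOM ethers, the allylic OCH2) that compete for the carbene. The hindered 2,3,4-trioxygenated diaryl ketone must be made and converted into A7. C4 is still unsubstituted in A9, so its allyl group must migrate from O7 by para-Claisen rearrangement at high temperature on the finished cis core.
- Comparison: in the chosen plan no alkene other than the reacting one is present when the reactive metal species is formed, and the C4 carbon is part of the design, not a late thermal step.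

Key step: step 11

Assumption: the sense of induction of the phosphoramidite on this trisubstituted enol ether cannot be predicted with confidence; the enantiomer of the ligand that delivers the (2R,3S) product is fixed in a first test and the route is written for it.

## Route

Step 1
Reactants: 1 3,4,5-trihydroxybenzaldehyde
Product: 2 3,5-dihydroxy-4-(methoxymethoxy)benzaldehyde
Conditions: MOMCl (1.0 equiv), K2CO3 (1.0 equiv), acetone, 0 °C to rt, N2
Reagents that add atoms: chloromethyl methyl ether, COCCl
Why: The 4-hydroxyl, para to the formyl group, is the most acidic of the three, so one equivalent of weak base forms the 4-phenoxide and Williamson etherification should stop at the mono-ether; selective 4-O-alkylation of 3,4-di- and 3,4,5-trihydroxybenzaldehydes is standard practice.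

Step 2
Reactants: 2 3,5-dihydroxy-4-(methoxymethoxy)benzaldehyde; 3 (4-chlorophenyl)boronic acid
Product: 4 3-(4-chlorophenoxy)-5-hydroxy-4-(methoxymethoxy)benzaldehyde
Conditions: Cu(OAc)2 (20 mol %), pyridine, 4 Å MS, CH2Cl2, O2 (1 atm), rt; 3 as limiting reagent (0.9 equiv)
Reagents that add atoms: none
Why: Chan–Lam O-arylation runs at room temperature and tolerates formyl, MOM and aryl chloride groups; the two hydroxyls of 2 are equivalent, so keeping 3 limiting should hold double arylation down, and unreacted 2 is recovered and recycled.

Step 3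
Reactants: 4 3-(4-chlorophenoxy)-5-hydroxy-4-(methoxymethoxy)benzaldehyde
Product: 5 3-(4-chlorophenoxy)-5-(dimethoxymethyl)-2-(methoxymethoxy)phenol
Conditions: HC(OMe)3, MeOH, PPTS (cat.), rt; Et3N quench
Reagents that add atoms: trimethyl orthoformate, COC(OC)OC; methanol, CO
Why: Acetalisation masks the formyl group so that the phosphonate anion of step 8 cannot olefinate its own aldehyde; pyridinium tosylate at room temperature is too weak an acid to cleave the aryl MOM ether.

Step 4
Reactants: 6 trimethyl phosphonoacetate
Product: 7 methyl 2-diazo-2-(dimethoxyphosphoryl)acetate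
Conditions: 4-AcNHC6H4SO2N3, DBU, MeCN, 0 °C to rt
Reagents that add atoms: 4-acetamidobenzenesulfonyl azide, CC(=O)Nc1ccc(cc1)S(=O)(=O)N=[N+]=[N-]
Why: Regitz diazo transfer to a doubly activated methylene group is routine, and the sulfonamide by-product is removed by filtration and chromatography.

Step 5
Reactants: 5 3-(4-chlorophenoxy)-5-(dimethoxymethyl)-2-(methoxymethoxy)phenol; 7 methyl 2-diazo-2-(dimethoxyphosphoryl)acetate
Product: 8 methyl 2-[3-(4-chlorophenoxy)-5-(dimethoxymethyl)-2-(methoxymethoxy)phenoxy]-2-(dimethoxyphosphoryl)acetate (racemic)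
Conditions: Rh2(OAc)4 (2 mol %), toluene, 80 °C, slow addition of 7
Reagents that add atoms: none
Why: Rhodium carbenoid O–H insertion into phenols is the established route to 2-aryloxy phosphonoacetates and outpaces C–H insertion or ylide formation at the acetal and ether oxygens; the new centre is racemic and disappears in step 8.

Step 6
Reactants: 9 4-hydroxy-3-iodobenzaldehyde; 10 (5-chloro-2-hydroxyphenyl)boronic acid
Product: 11 3-(5-chloro-2-hydroxyphenyl)-4-hydroxybenzaldehyde
Conditions: Pd(PPh3)4 (3 mol %), K2CO3, dioxane/H2O, 80 °C
Reagents that add atoms: none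
Why: Suzuki–Miyaura coupling; zerovalent palladium with triphenylphosphine inserts into the C–I bond far faster than into C–Cl, and the free phenols are tolerated as phenoxides.

Step 7
Reactants: 11 3-(5-chloro-2-hydroxyphenyl)-4-hydroxybenzaldehyde
Product: 12 3-[5-chloro-2-(methoxymethoxy)phenyl]-4-(methoxymethoxy)benzaldehyde
Conditions: NaH, MOMCl, DMF, 0 °C to rt
Reagents that add atoms: chloromethyl methyl ether, COCCl
Why: Williamson etherification of both phenoxides; the aldehyde has no enolisable hydrogen, and sodium hydride ensures that the hydrogen-bonded biphenol is fully alkylated.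

Step 8
Reactants: 8 methyl 2-[3-(4-chlorophenoxy)-5-(dimethoxymethyl)-2-(methoxymethoxy)phenoxy]-2-(dimethoxyphosphoryl)acetate; 12 3-[5-chloro-2-(methoxymethoxy)phenyl]-4-(methoxymethoxy)benzaldehyde
Product: 13 methyl (Z)-2-[3-(4-chlorophenoxy)-5-(dimethoxymethyl)-2-(methoxymethoxy)phenoxy]-3-{3-[5-chloro-2-(methoxymethoxy)phenyl]-4-(methoxymethoxy)phenyl}prop-2-enoate
Conditions: LiCl, DBU, MeCN, 0 °C to rt
Reagents that add atoms: none
Why: Horner–Wadsworth–Emmons olefination under Masamune–Roush conditions; reversible addition under a mild amine base should favour the isomer with the ester trans to the aryl group, which is Z because the aryloxy group outranks the ester, as in Z-selective syntheses of dehydroamino esters and 2-alkoxycinnamates. Any E isomer is removed by chromatography on triethylamine-buffered silica.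

Step 9
Reactants: 13 methyl (Z)-2-[3-(4-chlorophenoxy)-5-(dimethoxymethyl)-2-(methoxymethoxy)phenoxy]-3-{3-[5-chloro-2-(methoxymethoxy)phenyl]-4-(methoxymethoxy)phenyl}prop-2-enoate
Product: 14 methyl (Z)-2-[3-(4-chlorophenoxy)-5-formyl-2-(methoxymethoxy)phenoxy]-3-{3-[5-chloro-2-(methoxymethoxy)phenyl]-4-(methoxymethoxy)phenyl}prop-2-enoate
Conditions: AcOH/H2O/THF, rt
Reagents that add atoms: water, O
Why: An aryl dimethyl acetal with a para alkoxy group hydrolyses in dilute acetic acid far faster than aryl MOM ethers or the electron-poor enol ether, so only the formyl group should be released.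

Step 10
Reactants: 14 methyl (Z)-2-[3-(4-chlorophenoxy)-5-formyl-2-(methoxymethoxy)phenoxy]-3-{3-[5-chloro-2-(methoxymethoxy)phenyl]-4-(methoxymethoxy)phenyl}prop-2-enoate
Product: 15 methyl (Z)-2-{5-[(E)-(benzylimino)methyl]-3-(4-chlorophenoxy)-2-(methoxymethoxy)phenoxy}-3-{3-[5-chloro-2-(methoxymethoxy)phenyl]-4-(methoxymethoxy)phenyl}prop-2-enoate
Conditions: BnNH2 (1.0 equiv), 4 Å MS, CH2Cl2, rt; filtered, concentrated and used without chromatography
Reagents that add atoms: benzylamine, NCc1ccccc1
Why: Condensation of an aromatic aldehyde with a primary amine over molecular sieves gives the E aldimine cleanly; with one equivalent of amine at room temperature neither the ester nor the acrylate is attacked.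

Step 11
Reactants: 15 methyl (Z)-2-{5-[(E)-(benzylimino)methyl]-3-(4-chlorophenoxy)-2-(methoxymethoxy)phenoxy}-3-{3-[5-chloro-2-(methoxymethoxy)phenyl]-4-(methoxymethoxy)phenyl}prop-2-enoate
Product: 16 methyl (2R,3S)-4-[(E)-(benzylimino)methyl]-6-(4-chlorophenoxy)-3-{3-[5-chloro-2-(methoxymethoxy)phenyl]-4-(methoxymethoxy)phenyl}-7-(methoxymethoxy)-2,3-dihydro-1-benzofuran-2-carboxylate (2,3-cis)
Conditions: [RhCl(coe)2]2 (5 mol %; coe = cyclooctene), BINOL-derived N,N-bis(1-phenylethyl)phosphoramidite (15 mol %; diastereomer with the axis opposite in descriptor to both amine centres, enantiomer chosen for the 2R,3S product), toluene, 75 °C, argon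
Reagents that add atoms: none
Why: The closest known reaction type is the rhodium-catalysed, imine-directed intramolecular hydroarylation of meta-tethered aryl vinyl and allyl ethers, which includes trisubstituted, ester-bearing enol ethers that give cis-2,3-disubstituted dihydrobenzofurans. The imine nitrogen binds monovalent rhodium, which inserts reversibly into an ortho C–H bond to give a chelated aryl rhodium hydride (trivalent rhodium); the tethered alkene coordinates and inserts into Rh–H with hydrogen going to C2 and rhodium to C3, and C–C reductive elimination from the resulting six-membered rhodacycle forms C3–C3a and returns monovalent rhodium. The five-membered ring is closed in a formally 5-endo-trig sense with respect to C2=C3, reached not by direct attack on the alkene but by ring contraction of the rhodacycle. Hydrogen and C3a are delivered to the same face of the alkene, so the Z geometry (O1 and aryl cis) fixes the cis relation between the ester at C2 and the aryl group at C3, and the phosphoramidite on rhodium chooses the face and thereby the absolute configuration of both centres. Both C–H bonds ortho to the imine can be metalated, but only rhodium at C3a can reach the alkene, so metalation at the other position is unproductive and reversible. The aryl chlorides are inert to monovalent rhodium under these conditions and no terminal alkene is present for the hydride to isomerise. No base is present, so the cis ester should survive.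

Step 12
Reactants: 16 methyl (2R,3S)-4-[(E)-(benzylimino)methyl]-6-(4-chlorophenoxy)-3-{3-[5-chloro-2-(methoxymethoxy)phenyl]-4-(methoxymethoxy)phenyl}-7-(methoxymethoxy)-2,3-dihydro-1-benzofuran-2-carboxylate
Product: 17 methyl (2R,3S)-6-(4-chlorophenoxy)-3-{3-[5-chloro-2-(methoxymethoxy)phenyl]-4-(methoxymethoxy)phenyl}-4-formyl-7-(methoxymethoxy)-2,3-dihydro-1-benzofuran-2-carboxylate
Conditions: AcOH/H2O/THF, rt; aqueous extraction
Reagents that add atoms: water, O
Why: Aldimine hydrolysis is fast in dilute acetic acid, which removes the amine into the aqueous phase and is too mild to cleave MOM ethers or epimerise C2; the aldehyde is the point for purification and for measuring the enantiomeric purity.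

Step 13
Reactants: 17 methyl (2R,3S)-6-(4-chlorophenoxy)-3-{3-[5-chloro-2-(methoxymethoxy)phenyl]-4-(methoxymethoxy)phenyl}-4-formyl-7-(methoxymethoxy)-2,3-dihydro-1-benzofuran-2-carboxylate
Product: 18 methyl (2R,3S)-6-(4-chlorophenoxy)-3-{3-[5-chloro-2-(methoxymethoxy)phenyl]-4-(methoxymethoxy)phenyl}-4-(hydroxymethyl)-7-(methoxymethoxy)-2,3-dihydro-1-benzofuran-2-carboxylate
Conditions: NaBH4, THF/MeOH, −20 °C, short reaction time
Reagents that add atoms: none
Why: Borohydride reduces the aryl aldehyde much faster than the ester at low temperature, and the short cold contact keeps C2 from epimerising.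

Step 14
Reactants: 18 methyl (2R,3S)-6-(4-chlorophenoxy)-3-{3-[5-chloro-2-(methoxymethoxy)phenyl]-4-(methoxymethoxy)phenyl}-4-(hydroxymethyl)-7-(methoxymethoxy)-2,3-dihydro-1-benzofuran-2-carboxylate
Product: 19 methyl (2R,3S)-4-(bromomethyl)-6-(4-chlorophenoxy)-3-{3-[5-chloro-2-(methoxymethoxy)phenyl]-4-(methoxymethoxy)phenyl}-7-(methoxymethoxy)-2,3-dihydro-1-benzofuran-2-carboxylate
Conditions: CBr4, PPh3, CH2Cl2, 0 °C; quick filtration through silica, used at once
Reagents that add atoms: carbon tetrabromide, BrC(Br)(Br)Br
Why: The Appel reaction converts the only hydroxyl into the primary benzylic bromide under neutral conditions; the bromide is para to an alkoxy group and therefore reactive, so it is not stored.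

Step 15
Reactants: 19 methyl (2R,3S)-4-(bromomethyl)-6-(4-chlorophenoxy)-3-{3-[5-chloro-2-(methoxymethoxy)phenyl]-4-(methoxymethoxy)phenyl}-7-(methoxymethoxy)-2,3-dihydro-1-benzofuran-2-carboxylate
Product: 20 methyl (2R,3S)-4-allyl-6-(4-chlorophenoxy)-3-{3-[5-chloro-2-(methoxymethoxy)phenyl]-4-(methoxymethoxy)phenyl}-7-(methoxymethoxy)-2,3-dihydro-1-benzofuran-2-carboxylate
Conditions: Bu3SnCH=CH2, Pd(PPh3)4 (5 mol %), toluene, 80 °C; KF work-up
Reagents that add atoms: tributyl(vinyl)stannane, C=C[Sn](CCCC)(CCCC)CCCC
Why: Stille coupling of a benzylic bromide with a vinylstannane is a classical route to allylarenes; it needs no base, so the cis ester is safe, and the triphenylphosphine catalyst leaves the aryl chlorides untouched.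

Step 16
Reactants: 20 methyl (2R,3S)-4-allyl-6-(4-chlorophenoxy)-3-{3-[5-chloro-2-(methoxymethoxy)phenyl]-4-(methoxymethoxy)phenyl}-7-(methoxymethoxy)-2,3-dihydro-1-benzofuran-2-carboxylate
Product: 21 [(2R,3S)-4-allyl-6-(4-chlorophenoxy)-3-{3-[5-chloro-2-(methoxymethoxy)phenyl]-4-(methoxymethoxy)phenyl}-7-(methoxymethoxy)-2,3-dihydro-1-benzofuran-2-yl]methanol
Conditions: LiBH4, THF, 0 °C to rt
Reagents that add atoms: none
Why: LiBH4 reduces the activated 2-aryloxy ester to the primary alcohol without base and without touching the alkene or the aryl chlorides; with the carbonyl gone, C2 can no longer epimerise in the fluoride step that follows.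

Step 17
Reactants: 21 [(2R,3S)-4-allyl-6-(4-chlorophenoxy)-3-{3-[5-chloro-2-(methoxymethoxy)phenyl]-4-(methoxymethoxy)phenyl}-7-(methoxymethoxy)-2,3-dihydro-1-benzofuran-2-yl]methanol
Product: 22 [(2R,3S)-4-allyl-6-(4-allylphenoxy)-3-{3-[5-allyl-2-(methoxymethoxy)phenyl]-4-(methoxymethoxy)phenyl}-7-(methoxymethoxy)-2,3-dihydro-1-benzofuran-2-yl]methanol
Conditions: Bu3SnCH2CH=CH2 (3 equiv), Pd2(dba)3 (5 mol %), P(t-Bu)3 (20 mol %), CsF, dioxane, 100 °C
Reagents that add atoms: allyltributylstannane, C=CC[Sn](CCCC)(CCCC)CCCC
Why: Stille coupling of unactivated aryl chlorides is known with the electron-rich, bulky P(t-Bu)3 on palladium and fluoride activation of the stannane, and it transfers allyl groups; the free primary hydroxyl and the existing allyl group are tolerated.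

Step 18
Reactants: 22 [(2R,3S)-4-allyl-6-(4-allylphenoxy)-3-{3-[5-allyl-2-(methoxymethoxy)phenyl]-4-(methoxymethoxy)phenyl}-7-(methoxymethoxy)-2,3-dihydro-1-benzofuran-2-yl]methanol
Product: 23 magnolignan H, (2R,3S)-4-allyl-6-(4-allylphenoxy)-3-[3-(5-allyl-2-hydroxyphenyl)-4-hydroxyphenyl]-2-(hydroxymethyl)-2,3-dihydro-1-benzofuran-7-ol
Conditions: HCl, MeOH/THF, 45 °C
Reagents that add atoms: none
Why: Acid-catalysed acetal exchange with methanol removes the three aryl MOM ethers; no allyl group is ortho to a phenol, so acid-induced cyclisation is not possible, and neither stereocentre is adjacent to a carbonyl group.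

## Compound list

1 | 3,4,5-trihydroxybenzaldehyde | O=Cc1cc(O)c(O)c(O)c1 | starting material
2 | 3,5-dihydroxy-4-(methoxymethoxy)benzaldehyde | O=Cc1cc(O)c(OCOC)c(O)c1 | intermediate
3 | (4-chlorophenyl)boronic acid | OB(O)c1ccc(Cl)cc1 | starting material
4 | 3-(4-chlorophenoxy)-5-hydroxy-4-(methoxymethoxy)benzaldehyde | O=Cc1cc(O)c(OCOC)c(Oc2ccc(Cl)cc2)c1 | intermediate
5 | 3-(4-chlorophenoxy)-5-(dimethoxymethyl)-2-(methoxymethoxy)phenol | COC(OC)c1cc(O)c(OCOC)c(Oc2ccc(Cl)cc2)c1 | intermediate
6 | trimethyl phosphonoacetate | COC(=O)CP(=O)(OC)OC | starting material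
7 | methyl 2-diazo-2-(dimethoxyphosphoryl)acetate | COC(=O)C(=[N+]=[N-])P(=O)(OC)OC | intermediate
8 | methyl 2-[3-(4-chlorophenoxy)-5-(dimethoxymethyl)-2-(methoxymethoxy)phenoxy]-2-(dimethoxyphosphoryl)acetate (racemic) | COC(=O)C(Oc1cc(C(OC)OC)cc(Oc2ccc(Cl)cc2)c1OCOC)P(=O)(OC)OC | intermediate
9 | 4-hydroxy-3-iodobenzaldehyde | O=Cc1ccc(O)c(I)c1 | starting material
10 | (5-chloro-2-hydroxyphenyl)boronic acid | OB(O)c1cc(Cl)ccc1O | starting material
11 | 3-(5-chloro-2-hydroxyphenyl)-4-hydroxybenzaldehyde | O=Cc1ccc(O)c(-c2cc(Cl)ccc2O)c1 | intermediate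
12 | 3-[5-chloro-2-(methoxymethoxy)phenyl]-4-(methoxymethoxy)benzaldehyde | O=Cc1ccc(OCOC)c(-c2cc(Cl)ccc2OCOC)c1 | intermediate
13 | methyl (Z)-2-[3-(4-chlorophenoxy)-5-(dimethoxymethyl)-2-(methoxymethoxy)phenoxy]-3-{3-[5-chloro-2-(methoxymethoxy)phenyl]-4-(methoxymethoxy)phenyl}prop-2-enoate | COC(OC)c1cc(Oc2ccc(Cl)cc2)c(OCOC)c(O/C(C(=O)OC)=C\c2ccc(OCOC)c(-c3cc(Cl)ccc3OCOC)c2)c1 | intermediate
14 | methyl (Z)-2-[3-(4-chlorophenoxy)-5-formyl-2-(methoxymethoxy)phenoxy]-3-{3-[5-chloro-2-(methoxymethoxy)phenyl]-4-(methoxymethoxy)phenyl}prop-2-enoate | O=Cc1cc(Oc2ccc(Cl)cc2)c(OCOC)c(O/C(C(=O)OC)=C\c2ccc(OCOC)c(-c3cc(Cl)ccc3OCOC)c2)c1 | intermediate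
15 | methyl (Z)-2-{5-[(E)-(benzylimino)methyl]-3-(4-chlorophenoxy)-2-(methoxymethoxy)phenoxy}-3-{3-[5-chloro-2-(methoxymethoxy)phenyl]-4-(methoxymethoxy)phenyl}prop-2-enoate | Clc1ccc(Oc2cc(/C=N/Cc3ccccc3)cc(O/C(C(=O)OC)=C\c3ccc(OCOC)c(-c4cc(Cl)ccc4OCOC)c3)c2OCOC)cc1 | intermediate
16 | methyl (2R,3S)-4-[(E)-(benzylimino)methyl]-6-(4-chlorophenoxy)-3-{3-[5-chloro-2-(methoxymethoxy)phenyl]-4-(methoxymethoxy)phenyl}-7-(methoxymethoxy)-2,3-dihydro-1-benzofuran-2-carboxylate | Clc1ccc(Oc2cc(/C=N/Cc3ccccc3)c3c(c2OCOC)O[C@@H](C(=O)OC)[C@H]3c2ccc(OCOC)c(-c3cc(Cl)ccc3OCOC)c2)cc1 | intermediate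
17 | methyl (2R,3S)-6-(4-chlorophenoxy)-3-{3-[5-chloro-2-(methoxymethoxy)phenyl]-4-(methoxymethoxy)phenyl}-4-formyl-7-(methoxymethoxy)-2,3-dihydro-1-benzofuran-2-carboxylate | Clc1ccc(Oc2cc(C=O)c3c(c2OCOC)O[C@@H](C(=O)OC)[C@H]3c2ccc(OCOC)c(-c3cc(Cl)ccc3OCOC)c2)cc1 | intermediate
18 | methyl (2R,3S)-6-(4-chlorophenoxy)-3-{3-[5-chloro-2-(methoxymethoxy)phenyl]-4-(methoxymethoxy)phenyl}-4-(hydroxymethyl)-7-(methoxymethoxy)-2,3-dihydro-1-benzofuran-2-carboxylate | Clc1ccc(Oc2cc(CO)c3c(c2OCOC)O[C@@H](C(=O)OC)[C@H]3c2ccc(OCOC)c(-c3cc(Cl)ccc3OCOC)c2)cc1 | intermediate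
19 | methyl (2R,3S)-4-(bromomethyl)-6-(4-chlorophenoxy)-3-{3-[5-chloro-2-(methoxymethoxy)phenyl]-4-(methoxymethoxy)phenyl}-7-(methoxymethoxy)-2,3-dihydro-1-benzofuran-2-carboxylate | Clc1ccc(Oc2cc(CBr)c3c(c2OCOC)O[C@@H](C(=O)OC)[C@H]3c2ccc(OCOC)c(-c3cc(Cl)ccc3OCOC)c2)cc1 | intermediate
20 | methyl (2R,3S)-4-allyl-6-(4-chlorophenoxy)-3-{3-[5-chloro-2-(methoxymethoxy)phenyl]-4-(methoxymethoxy)phenyl}-7-(methoxymethoxy)-2,3-dihydro-1-benzofuran-2-carboxylate | Clc1ccc(Oc2cc(CC=C)c3c(c2OCOC)O[C@@H](C(=O)OC)[C@H]3c2ccc(OCOC)c(-c3cc(Cl)ccc3OCOC)c2)cc1 | intermediate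
21 | [(2R,3S)-4-allyl-6-(4-chlorophenoxy)-3-{3-[5-chloro-2-(methoxymethoxy)phenyl]-4-(methoxymethoxy)phenyl}-7-(methoxymethoxy)-2,3-dihydro-1-benzofuran-2-yl]methanol | Clc1ccc(Oc2cc(CC=C)c3c(c2OCOC)O[C@@H](CO)[C@H]3c2ccc(OCOC)c(-c3cc(Cl)ccc3OCOC)c2)cc1 | intermediate
22 | [(2R,3S)-4-allyl-6-(4-allylphenoxy)-3-{3-[5-allyl-2-(methoxymethoxy)phenyl]-4-(methoxymethoxy)phenyl}-7-(methoxymethoxy)-2,3-dihydro-1-benzofuran-2-yl]methanol | C=CCc1ccc(Oc2cc(CC=C)c3c(c2OCOC)O[C@@H](CO)[C@H]3c2ccc(OCOC)c(-c3cc(CC=C)ccc3OCOC)c2)cc1 | intermediate
23 | magnolignan H, (2R,3S)-4-allyl-6-(4-allylphenoxy)-3-[3-(5-allyl-2-hydroxyphenyl)-4-hydroxyphenyl]-2-(hydroxymethyl)-2,3-dihydro-1-benzofuran-7-ol | C=CCc1ccc(Oc2cc(CC=C)c3c(c2O)O[C@@H](CO)[C@H]3c2ccc(O)c(-c3cc(CC=C)ccc3O)c2)cc1 | target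

## Step count and least certain steps

Total: 18 steps. Longest linear sequence: 15 steps (steps 1, 2, 3, 5 and 8 to 18, from 1 to 23); the side branches are step 4 (7 from 6) and steps 6 and 7 (12 from 9 and 10).

Step 11 (key step). The most likely failure is slow alkene insertion and reductive elimination with a trisubstituted, ester-bearing enol ether when rhodium carries a pi-acidic phosphoramidite. Reversible hydrometalation would then scramble the alkene geometry, leaking into the trans series, and facial selectivity would be poor. The fallback moves the stereocontrol from the ligand to the imine and uses a more electron-rich phosphine. Setting out from aldehyde 14, condensation with 1-aminoindane (the enantiomer that leads to the required 2R,3S configuration) would give the 1-indanyl aldimine of 14 F1. Cyclisation with [RhCl(coe)2]2 and (dicyclohexylphosphino)ferrocene, (C5H5)Fe(C5H4PCy2), in toluene at 75 °C would give the cyclised 1-indanyl imine F2, the auxiliary choosing the face. Mild acid hydrolysis returns to the route at 17, where the minor enantiomer is removed by crystallisation.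

Step 17. The two chlorides sit para to oxygen, so oxidative addition is slow, and at 100 °C palladium hydride species can move the new and the existing allyl double bonds into conjugation; an incomplete second coupling is the other likely outcome. The fallback reverses the polarity of the coupling. Setting out from 21, Miyaura borylation of both chlorides (B2pin2, Pd2(dba)3, XPhos, KOAc, dioxane, 100 °C), a reaction with a long record on electron-rich aryl chlorides, would give the bis(pinacolboronate) of 21 F3. Allyl transfer from allyl bromide (Pd(PPh3)4, K2CO3, THF/H2O, 60 °C) then proceeds through a pi-allyl palladium species without a hot fluoride step and comes back to the route at 22.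

Step 8. The olefination may give an unfavourable Z/E ratio or isomers that do not separate at the acetal stage; E material would be carried into the trans series by the stereospecific key step. The fallback builds the alkene by aldol addition and elimination. Setting out from 5, O-alkylation with methyl bromoacetate (K2CO3, acetone) would give the aryloxyacetate F4. Addition of its lithium enolate (LiN(i-Pr)2, THF, −78 °C) to 12 would give the beta-hydroxy ester F5 as a mixture of diastereomers. Mesylation and DBU-induced E1cB elimination, which passes through the ester enolate, should settle on the more stable Z isomer and come back to the route at 13. Residual E isomer from either road can be equilibrated with catalytic iodine under light.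

Step 2. With two equivalent hydroxyls the mono-arylation is statistical; over-arylation and copper-mediated oxidation of the electron-rich diol would lower throughput further. The fallback removes the symmetry problem. Setting out from 1, the vicinal 3,4-diol is tied up with Ph2CCl2 and K2CO3 in MeCN as the diphenylmethylene ketal F6. Its single free hydroxyl undergoes the Chan–Lam coupling with 3 to give the aryl ether F7, and hot aqueous acetic acid removes the ketal to give the catechol F8. Selective MOM protection of the hydroxyl para to the formyl group, as in step 1, comes back to the route at 4.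

## Further compounds

F1 | step 11 | methyl (Z)-2-{3-(4-chlorophenoxy)-5-[(E)-(2,3-dihydro-1H-inden-1-ylimino)methyl]-2-(methoxymethoxy)phenoxy}-3-{3-[5-chloro-2-(methoxymethoxy)phenyl]-4-(methoxymethoxy)phenyl}prop-2-enoate (one enantiomer; indanyl stereocentre left unspecified in the SMILES of F1 and F2) | Clc1ccc(Oc2cc(/C=N/C3CCc4ccccc34)cc(O/C(C(=O)OC)=C\c3ccc(OCOC)c(-c4cc(Cl)ccc4OCOC)c3)c2OCOC)cc1
F2 | step 11 | methyl (2R,3S)-6-(4-chlorophenoxy)-3-{3-[5-chloro-2-(methoxymethoxy)phenyl]-4-(methoxymethoxy)phenyl}-4-[(E)-(2,3-dihydro-1H-inden-1-ylimino)methyl]-7-(methoxymethoxy)-2,3-dihydro-1-benzofuran-2-carboxylate | Clc1ccc(Oc2cc(/C=N/C3CCc4ccccc34)c3c(c2OCOC)O[C@@H](C(=O)OC)[C@H]3c2ccc(OCOC)c(-c3cc(Cl)ccc3OCOC)c2)cc1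
F3 | step 17 | [(2R,3S)-4-allyl-7-(methoxymethoxy)-3-{4-(methoxymethoxy)-3-[2-(methoxymethoxy)-5-(4,4,5,5-tetramethyl-1,3,2-dioxaborolan-2-yl)phenyl]phenyl}-6-[4-(4,4,5,5-tetramethyl-1,3,2-dioxaborolan-2-yl)phenoxy]-2,3-dihydro-1-benzofuran-2-yl]methanol | CC1(C)OB(OC1(C)C)c1ccc(Oc2cc(CC=C)c3c(c2OCOC)O[C@@H](CO)[C@H]3c2ccc(OCOC)c(-c3cc(B4OC(C)(C)C(C)(C)O4)ccc3OCOC)c2)cc1
F4 | step 8 | methyl 2-[3-(4-chlorophenoxy)-5-(dimethoxymethyl)-2-(methoxymethoxy)phenoxy]acetate | COC(=O)COc1cc(C(OC)OC)cc(Oc2ccc(Cl)cc2)c1OCOC
F5 | step 8 | methyl 2-[3-(4-chlorophenoxy)-5-(dimethoxymethyl)-2-(methoxymethoxy)phenoxy]-3-{3-[5-chloro-2-(methoxymethoxy)phenyl]-4-(methoxymethoxy)phenyl}-3-hydroxypropanoate (mixture of diastereomers) | COC(=O)C(Oc1cc(C(OC)OC)cc(Oc2ccc(Cl)cc2)c1OCOC)C(O)c1ccc(OCOC)c(-c2cc(Cl)ccc2OCOC)c1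
F6 | step 2 | 7-hydroxy-2,2-diphenyl-1,3-benzodioxole-5-carbaldehyde | O=Cc1cc(O)c2OC(c3ccccc3)(c3ccccc3)Oc2c1
F7 | step 2 | 7-(4-chlorophenoxy)-2,2-diphenyl-1,3-benzodioxole-5-carbaldehyde | O=Cc1cc(Oc2ccc(Cl)cc2)c2OC(c3ccccc3)(c3ccccc3)Oc2c1
F8 | step 2 | 3-(4-chlorophenoxy)-4,5-dihydroxybenzaldehyde | O=Cc1cc(O)c(O)c(Oc2ccc(Cl)cc2)c1
A1 | alternative 1 | 2-[5-allyl-3-(4-allylphenoxy)-2-(pivaloyloxy)phenoxy]acetyl chloride | O=C(Cl)COc1cc(CC=C)cc(Oc2ccc(CC=C)cc2)c1OC(=O)C(C)(C)C
A2 | alternative 1 | 3-[5-allyl-2-(pivaloyloxy)phenyl]-4-(pivaloyloxy)benzaldehyde | O=Cc1ccc(OC(=O)C(C)(C)C)c(-c2cc(CC=C)ccc2OC(=O)C(C)(C)C)c1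
A3 | alternative 1 | cis-3-[5-allyl-3-(4-allylphenoxy)-2-(pivaloyloxy)phenoxy]-4-{3-[5-allyl-2-(pivaloyloxy)phenyl]-4-(pivaloyloxy)phenyl}oxetan-2-one | O=C1O[C@@H](c2ccc(OC(=O)C(C)(C)C)c(-c3cc(CC=C)ccc3OC(=O)C(C)(C)C)c2)[C@H]1Oc1cc(CC=C)cc(Oc2ccc(CC=C)cc2)c1OC(=O)C(C)(C)C
A4 | alternative 2 | 2-(allyloxy)-3-(4-allylphenoxy)-6-{hydroxy[3-(5-allyl-2-(methoxymethoxy)phenyl)-4-(methoxymethoxy)phenyl]methyl}phenol (racemic) | OC(c1ccc(Oc2ccc(CC=C)cc2)c(OCC=C)c1O)c1ccc(OCOC)c(-c2cc(CC=C)ccc2OCOC)c1
A5 | alternative 2 | 2,2-dimethyl-1,3-dioxole | CC1(C)OC=CO1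
A6 | alternative 2 | all-cis 8-(allyloxy)-7-(4-allylphenoxy)-4-{3-[5-allyl-2-(methoxymethoxy)phenyl]-4-(methoxymethoxy)phenyl}chromane-2,3-diol acetonide | C=CCc1ccc(Oc2ccc3c(c2OCC=C)O[C@H]4OC(C)(C)O[C@H]4[C@H]3c2ccc(OCOC)c(-c3cc(CC=C)ccc3OCOC)c2)cc1
A7 | alternative 3 | hydrazone of [3-(allyloxy)-4-(4-allylphenoxy)-2-(2-triisopropylsilyloxyethoxy)phenyl]{3-[5-allyl-2-(methoxymethoxy)phenyl]-4-(methoxymethoxy)phenyl}methanone | NN=C(c1ccc(Oc2ccc(CC=C)cc2)c(OCC=C)c1OCCO[Si](C(C)C)(C(C)C)C(C)C)c1ccc(OCOC)c(-c2cc(CC=C)ccc2OCOC)c1
A8 | alternative 3 | [3-(allyloxy)-4-(4-allylphenoxy)-2-(2-triisopropylsilyloxyethoxy)phenyl]{3-[5-allyl-2-(methoxymethoxy)phenyl]-4-(methoxymethoxy)phenyl}diazomethane | [N-]=[N+]=C(c1ccc(Oc2ccc(CC=C)cc2)c(OCC=C)c1OCCO[Si](C(C)C)(C(C)C)C(C)C)c1ccc(OCOC)c(-c2cc(CC=C)ccc2OCOC)c1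
A9 | alternative 3 | cis-7-(allyloxy)-6-(4-allylphenoxy)-3-{3-[5-allyl-2-(methoxymethoxy)phenyl]-4-(methoxymethoxy)phenyl}-2-(triisopropylsilyloxymethyl)-2,3-dihydrobenzofuran | C=CCc1ccc(Oc2ccc3c(c2OCC=C)O[C@@H](CO[Si](C(C)C)(C(C)C)C(C)C)[C@H]3c2ccc(OCOC)c(-c3cc(CC=C)ccc3OCOC)c2)cc1
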